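The route rests on reading the ring-fusion bond C3a'–C9a', shared by the cyclopentane and the dihydropyran, as an aldol bond. With the benzylic carbon C9' raised to a ketone, the methyl-bearing C9a' becomes an enolate carbon, the O-bearing C3a' an aldehyde carbon, and the aryl–O bond ortho to that ketone an SNAr bond. One basic operation on an open-chain keto aldehyde thus closes the cyclopentane by C3a'–C9a' bond formation and then the pyranone by fluoride displacement, giving the cis-fused tetracycle with two new stereocentres. The precursor is a menthone-derived cyclohexenecarbaldehyde whose quaternary carbon carries a 4-aryl-3-methyl-4-oxobutyl chain (aryl = 2-fluoro-4,6-dimethoxyphenyl). Isobutyl addition, ionic reduction, diformylation and demethylation complete the synthesis.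

Key step: step 9

Remark: primed locants are those of the spiro[cyclohex-2-ene-1,3'-cyclopenta[b]chromene] name of the target (C1 = C3' is the spiro carbon); 2 and 3 are carried as epimer mixtures at the isopropyl-bearing carbon, which becomes sp2 in step 3, and 10 and 14 as epimer mixtures at centres that are erased in the next step.

Step 1
Reactants: 1 (–)-menthone, (2S,5R)-5-methyl-2-(propan-2-yl)cyclohexan-1-one
Product: 2 (3R)-2-(hydroxymethylidene)-3-methyl-6-(propan-2-yl)cyclohexan-1-one (enol form of the β-keto aldehyde; C6 epimers)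
Conditions: NaH, HCO2Et, EtOH (cat.), THF, 0 °C → rt; aq. HCl
Reagents that add atoms: ethyl formate, CCOC=O
Why: Crossed Claisen condensation (formylation) can only end at the CH2 flank, where the product survives as its stabilised enolate, so the formyl carbon enters next to the methyl-bearing carbon, which is β to the carbonyl and keeps its (R) configuration.

Step 2
Reactants: 2 (3R)-2-(hydroxymethylidene)-3-methyl-6-(propan-2-yl)cyclohexan-1-one
Product: 3 (1S,2R)-2-methyl-6-oxo-5-(propan-2-yl)-1-(prop-2-en-1-yl)cyclohexane-1-carbaldehyde (C5 epimers)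
Conditions: allyl methyl carbonate, Pd(PPh3)4 (cat.), THF, rt
Reagents that add atoms: allyl methyl carbonate, C=CCOC(=O)OC
Why: Tsuji–Trost C-allylation of the soft β-keto aldehyde enolate (any O-allyl enol ether re-ionises under the catalyst) should occur anti to the adjacent methyl group, held pseudoaxial by allylic strain with the exocyclic enolate, which sets the quaternary carbon with allyl trans and formyl cis to that methyl.

Step 3
Reactants: 3 (1S,2R)-2-methyl-6-oxo-5-(propan-2-yl)-1-(prop-2-en-1-yl)cyclohexane-1-carbaldehyde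
Product: 4 (5R,6R)-6-formyl-5-methyl-2-(propan-2-yl)-6-(prop-2-en-1-yl)cyclohex-1-en-1-yl trifluoromethanesulfonate
Conditions: LiTMP, THF, −78 → −20 °C; N-(5-chloropyridin-2-yl)bis(trifluoromethanesulfonyl)imide, −78 °C → rt
Reagents that add atoms: N-(5-chloropyridin-2-yl)-1,1,1-trifluoro-N-(trifluoromethanesulfonyl)methanesulfonamide, O=S(=O)(N(c1ccc(Cl)cn1)S(=O)(=O)C(F)(F)F)C(F)(F)F
Why: Regiospecific enol triflate formation, because the only α-hydrogen sits on the isopropyl-bearing carbon and the hindered amide base can neither add to nor reduce the neopentyl aldehyde; no stereocentre is formed and the epimeric centre is removed.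

Step 4
Reactants: 4 (5R,6R)-6-formyl-5-methyl-2-(propan-2-yl)-6-(prop-2-en-1-yl)cyclohex-1-en-1-yl trifluoromethanesulfonate
Product: 5 (1R,6R)-6-methyl-3-(propan-2-yl)-1-(prop-2-en-1-yl)cyclohex-2-ene-1-carbaldehyde
Conditions: Pd(OAc)2 (cat.), PPh3, HCO2H, Bu3N, DMF, 60 °C
Reagents that add atoms: none
Why: Palladium-catalysed formate reduction of an enol triflate (oxidative addition, decarboxylation of formate to the vinylpalladium hydride, reductive elimination) replaces OTf by H without moving the double bond and should leave the aldehyde and the terminal alkene untouched.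

Step 5
Reactants: 6 1-fluoro-3,5-dimethoxybenzene
Product: 7 1-(2-fluoro-4,6-dimethoxyphenyl)propan-1-one
Conditions: propanoic anhydride, Sc(OTf)3 (cat.), MeNO2, 50 °C
Reagents that add atoms: propanoic anhydride, CCC(=O)OC(=O)CC
Why: Friedel–Crafts acylation should go to C2, para to one methoxy group and ortho to the small fluorine, rather than to the position flanked by both methoxy groups, as is usual for 5-substituted 1,3-dimethoxybenzenes.

Step 6
Reactants: 7 1-(2-fluoro-4,6-dimethoxyphenyl)propan-1-one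
Product: 8 1-(2-fluoro-4,6-dimethoxyphenyl)-2-methylprop-2-en-1-one
Conditions: (CH2O)n, i-Pr2NH·CF3CO2H, CF3CO2H (cat.), THF, reflux
Reagents that add atoms: paraformaldehyde (as formaldehyde), C=O
Why: Mannich-type α-methylenation (aminomethylation of the enol, then β-elimination of the amine) turns the ethyl ketone into the isopropenyl ketone; no stereocentre is involved.

Step 7
Reactants: 5 (1R,6R)-6-methyl-3-(propan-2-yl)-1-(prop-2-en-1-yl)cyclohex-2-ene-1-carbaldehyde; 8 1-(2-fluoro-4,6-dimethoxyphenyl)-2-methylprop-2-en-1-one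
Product: 9 (1R,6R)-1-[(2E)-4-(2-fluoro-4,6-dimethoxyphenyl)-3-methyl-4-oxobut-2-en-1-yl]-6-methyl-3-(propan-2-yl)cyclohex-2-ene-1-carbaldehyde
Conditions: second-generation Hoveyda–Grubbs catalyst (5 mol %), 8 (3 equiv), CH2Cl2, 40 °C
Reagents that add atoms: none
Why: Olefin cross-metathesis of the terminal allyl group with the slowly homodimerising 1,1-disubstituted enone should give the (E)-trisubstituted enone with loss of ethene, the hindered ring alkene and the aldehyde being inert; the alkene geometry is of no consequence.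

Step 8
Reactants: 9 (1R,6R)-1-[(2E)-4-(2-fluoro-4,6-dimethoxyphenyl)-3-methyl-4-oxobut-2-en-1-yl]-6-methyl-3-(propan-2-yl)cyclohex-2-ene-1-carbaldehyde
Product: 10 (1R,6R)-1-[4-(2-fluoro-4,6-dimethoxyphenyl)-3-methyl-4-oxobutyl]-6-methyl-3-(propan-2-yl)cyclohex-2-ene-1-carbaldehyde (side-chain C3 epimers)
Conditions: H2 (1 atm), 5% Pd/C, EtOAc, rt, stopped after one equivalent
Reagents that add atoms: none
Why: Heterogeneous hydrogenation should reduce the conjugated acyclic C=C much faster than the trisubstituted ring alkene shielded by the neighbouring quaternary carbon; the new α-methyl centre forms as an epimer mixture that is erased by enolisation in step 9.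

Step 9
Reactants: 10 (1R,6R)-1-[4-(2-fluoro-4,6-dimethoxyphenyl)-3-methyl-4-oxobutyl]-6-methyl-3-(propan-2-yl)cyclohex-2-ene-1-carbaldehyde
Product: 13 (1R,3a'R,6R,9a'S)-6',8'-dimethoxy-6,9a'-dimethyl-3-(propan-2-yl)-1',2',3a',9a'-tetrahydro-9'H-spiro[cyclohex-2-ene-1,3'-cyclopenta[b]chromen]-9'-one, via potassium enolate 11 (not isolated), via potassium cis-aldolate 12 (not isolated)
Conditions: t-BuOK (1.2 equiv), THF–DMF, 0 → 40 °C, 0.01 M
Reagents that add atoms: none
Why: tert-Butoxide reversibly deprotonates the only acidic C–H (the α-CH of the aryl ketone; the aldehyde α-carbon is quaternary) to give enolate 11, which adds to the aldehyde in a 5-(enolexo)-exo-trig aldol cyclisation and so closes the cyclopentane through the C3a'–C9a' bond. In the cis-aldolate 12 the alkoxide lies next to the aroyl group and displaces fluoride ortho to the ketone by addition–elimination through a Meisenheimer adduct (6-exo closure of the pyranone); the closest known reaction types are the intramolecular aldol cyclisation and the base-mediated closure of 2-fluorophenyl β-hydroxy ketones to chroman-4-ones. The trans-aldolate cannot reach the arene and reverts by retro-aldol reaction, so the irreversible substitution drains the equilibrium and the cis ring fusion (relative configuration of C3a' and C9a') is enforced by the tether. Their configuration relative to the spiro carbon is set by that existing centre under Curtin–Hammett control: the alkoxide and the arene it attacks should lie on the side of the flat vinylic C2–H of the cyclohexene, while C3a'–H faces the C6 methine that carries the methyl group. The step needs enolisation at one site only and intramolecular rather than intermolecular substitution, which the single acidic C–H, the bulky alkoxide base and high dilution should secure, and the two methoxy groups, both meta to the C–F carbon, do not deactivate the substitution.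

Step 10
Reactants: 13 (1R,3a'R,6R,9a'S)-6',8'-dimethoxy-6,9a'-dimethyl-3-(propan-2-yl)-1',2',3a',9a'-tetrahydro-9'H-spiro[cyclohex-2-ene-1,3'-cyclopenta[b]chromen]-9'-one
Product: 14 (1R,3a'R,6R,9a'S)-6',8'-dimethoxy-6,9a'-dimethyl-9'-(2-methylpropyl)-3-(propan-2-yl)-1',2',9',9a'-tetrahydro-3a'H-spiro[cyclohex-2-ene-1,3'-cyclopenta[b]chromen]-9'-ol (C9' epimers)
Conditions: i-BuLi, CeCl3, THF, −78 → 0 °C; aq. NH4Cl
Reagents that add atoms: isobutyllithium, CC(C)C[Li]
Why: 1,2-Addition of an organocerium reagent, which is weakly basic and not prone to β-hydride reduction, to the hindered, non-enolisable aryl ketone; the configuration of the new carbinol carbon is irrelevant because it is ionised in step 11.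

Step 11
Reactants: 14 (1R,3a'R,6R,9a'S)-6',8'-dimethoxy-6,9a'-dimethyl-9'-(2-methylpropyl)-3-(propan-2-yl)-1',2',9',9a'-tetrahydro-3a'H-spiro[cyclohex-2-ene-1,3'-cyclopenta[b]chromen]-9'-ol
Product: 15 (1R,3a'S,6R,9'S,9a'R)-6',8'-dimethoxy-6,9a'-dimethyl-9'-(2-methylpropyl)-3-(propan-2-yl)-1',2',9',9a'-tetrahydro-3a'H-spiro[cyclohex-2-ene-1,3'-cyclopenta[b]chromene]
Conditions: Et3SiH, CF3CO2H, CH2Cl2, −40 °C
Reagents that add atoms: none
Why: Ionic hydrogenation: the tertiary, trioxygenated benzylic alcohol ionises far below the temperature at which the ring alkene is protonated, and hydride should reach the planar C9' cation from the convex face of the cis-fused bicycle, anti to the pseudoaxial cyclopentane methylene C1' and away from the spiro ring, which places H cis to the C9a' methyl and C3a'–H and gives the (9'S) centre.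

Step 12
Reactants: 15 (1R,3a'S,6R,9'S,9a'R)-6',8'-dimethoxy-6,9a'-dimethyl-9'-(2-methylpropyl)-3-(propan-2-yl)-1',2',9',9a'-tetrahydro-3a'H-spiro[cyclohex-2-ene-1,3'-cyclopenta[b]chromene]
Product: 16 (1R,3a'S,6R,9'S,9a'R)-6',8'-dimethoxy-6,9a'-dimethyl-9'-(2-methylpropyl)-3-(propan-2-yl)-1',2',9',9a'-tetrahydro-3a'H-spiro[cyclohex-2-ene-1,3'-cyclopenta[b]chromene]-5',7'-dicarbaldehyde
Conditions: Cl2CHOMe (excess), TiCl4, CH2Cl2, −78 → 0 °C; H2O
Reagents that add atoms: dichloromethyl methyl ether, COC(Cl)Cl; water, O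
Why: Rieche formylation, in which both free positions of the phloroglucinol triether ring (C5' and C7'), each ortho or para to three oxygens, should be formylated in turn by excess reagent, the α-chloro ethers being hydrolysed to the aldehydes on work-up.

Step 13
Reactants: 16 (1R,3a'S,6R,9'S,9a'R)-6',8'-dimethoxy-6,9a'-dimethyl-9'-(2-methylpropyl)-3-(propan-2-yl)-1',2',9',9a'-tetrahydro-3a'H-spiro[cyclohex-2-ene-1,3'-cyclopenta[b]chromene]-5',7'-dicarbaldehyde
Product: 17 (1R,3a'S,6R,9'S,9a'R)-6',8'-dihydroxy-6,9a'-dimethyl-9'-(2-methylpropyl)-3-(propan-2-yl)-1',2',9',9a'-tetrahydro-3a'H-spiro[cyclohex-2-ene-1,3'-cyclopenta[b]chromene]-5',7'-dicarbaldehyde (CNP0121396.3)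
Conditions: BCl3, CH2Cl2, −78 → 0 °C; H2O
Reagents that add atoms: none
Why: Chelation-assisted aryl methyl ether cleavage, in which BCl3 bridges each formyl oxygen and the neighbouring methoxy group and chloride removes the methyl groups, while the secondary alkyl aryl ether of the pyran ring and the alkene should survive at low temperature.

Compound list
1 | (–)-menthone, (2S,5R)-5-methyl-2-(propan-2-yl)cyclohexan-1-one | CC(C)[C@@H]1CC[C@@H](C)CC1=O | starting material
2 | (3R)-2-(hydroxymethylidene)-3-methyl-6-(propan-2-yl)cyclohexan-1-one (C6 epimers) | CC(C)C1CC[C@@H](C)C(=CO)C1=O | intermediate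
3 | (1S,2R)-2-methyl-6-oxo-5-(propan-2-yl)-1-(prop-2-en-1-yl)cyclohexane-1-carbaldehyde (C5 epimers) | C=CC[C@@]1(C=O)[C@H](C)CCC(C(C)C)C1=O | intermediate
4 | (5R,6R)-6-formyl-5-methyl-2-(propan-2-yl)-6-(prop-2-en-1-yl)cyclohex-1-en-1-yl trifluoromethanesulfonate | C=CC[C@@]1(C=O)[C@H](C)CCC(C(C)C)=C1OS(=O)(=O)C(F)(F)F | intermediate
5 | (1R,6R)-6-methyl-3-(propan-2-yl)-1-(prop-2-en-1-yl)cyclohex-2-ene-1-carbaldehyde | C=CC[C@@]1(C=O)[C@H](C)CCC(C(C)C)=C1 | intermediate
6 | 1-fluoro-3,5-dimethoxybenzene | COc1cc(F)cc(OC)c1 | starting material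
7 | 1-(2-fluoro-4,6-dimethoxyphenyl)propan-1-one | CCC(=O)c1c(F)cc(OC)cc1OC | intermediate
8 | 1-(2-fluoro-4,6-dimethoxyphenyl)-2-methylprop-2-en-1-one | C=C(C)C(=O)c1c(F)cc(OC)cc1OC | intermediate
9 | (1R,6R)-1-[(2E)-4-(2-fluoro-4,6-dimethoxyphenyl)-3-methyl-4-oxobut-2-en-1-yl]-6-methyl-3-(propan-2-yl)cyclohex-2-ene-1-carbaldehyde | COc1cc(F)c(C(=O)/C(C)=C/C[C@@]2(C=O)[C@H](C)CCC(C(C)C)=C2)c(OC)c1 | intermediate
10 | (1R,6R)-1-[4-(2-fluoro-4,6-dimethoxyphenyl)-3-methyl-4-oxobutyl]-6-methyl-3-(propan-2-yl)cyclohex-2-ene-1-carbaldehyde (side-chain C3 epimers) | COc1cc(F)c(C(=O)C(C)CC[C@@]2(C=O)[C@H](C)CCC(C(C)C)=C2)c(OC)c1 | intermediate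
11 | potassium 1-(2-fluoro-4,6-dimethoxyphenyl)-4-[(1R,6R)-1-formyl-6-methyl-3-(propan-2-yl)cyclohex-2-en-1-yl]-2-methylbut-1-en-1-olate (not isolated) | [K+].COc1cc(F)c(C([O-])=C(C)CC[C@@]2(C=O)[C@H](C)CCC(C(C)C)=C2)c(OC)c1 | intermediate
12 | potassium (1R,2S,5R,10R)-2-(2-fluoro-4,6-dimethoxybenzoyl)-2,10-dimethyl-7-(propan-2-yl)spiro[4.5]dec-6-en-1-olate (not isolated) | [K+].[O-][C@H]1[C@@](C)(C(=O)c2c(F)cc(OC)cc2OC)CC[C@@]13C=C(C(C)C)CC[C@H]3C | intermediate
13 | (1R,3a'R,6R,9a'S)-6',8'-dimethoxy-6,9a'-dimethyl-3-(propan-2-yl)-1',2',3a',9a'-tetrahydro-9'H-spiro[cyclohex-2-ene-1,3'-cyclopenta[b]chromen]-9'-one | O=C1c2c(OC)cc(OC)cc2O[C@H]2[C@]1(C)CC[C@@]21C=C(C(C)C)CC[C@H]1C | intermediate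
14 | (1R,3a'R,6R,9a'S)-6',8'-dimethoxy-6,9a'-dimethyl-9'-(2-methylpropyl)-3-(propan-2-yl)-1',2',9',9a'-tetrahydro-3a'H-spiro[cyclohex-2-ene-1,3'-cyclopenta[b]chromen]-9'-ol (C9' epimers) | CC(C)CC1(O)c2c(OC)cc(OC)cc2O[C@H]2[C@]1(C)CC[C@@]21C=C(C(C)C)CC[C@H]1C | intermediate
15 | (1R,3a'S,6R,9'S,9a'R)-6',8'-dimethoxy-6,9a'-dimethyl-9'-(2-methylpropyl)-3-(propan-2-yl)-1',2',9',9a'-tetrahydro-3a'H-spiro[cyclohex-2-ene-1,3'-cyclopenta[b]chromene] | CC(C)C[C@@H]1c2c(OC)cc(OC)cc2O[C@H]2[C@]1(C)CC[C@@]21C=C(C(C)C)CC[C@H]1C | intermediate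
16 | (1R,3a'S,6R,9'S,9a'R)-6',8'-dimethoxy-6,9a'-dimethyl-9'-(2-methylpropyl)-3-(propan-2-yl)-1',2',9',9a'-tetrahydro-3a'H-spiro[cyclohex-2-ene-1,3'-cyclopenta[b]chromene]-5',7'-dicarbaldehyde | CC(C)C[C@@H]1c2c(OC)c(C=O)c(OC)c(C=O)c2O[C@H]2[C@]1(C)CC[C@@]21C=C(C(C)C)CC[C@H]1C | intermediate
17 | (1R,3a'S,6R,9'S,9a'R)-6',8'-dihydroxy-6,9a'-dimethyl-9'-(2-methylpropyl)-3-(propan-2-yl)-1',2',9',9a'-tetrahydro-3a'H-spiro[cyclohex-2-ene-1,3'-cyclopenta[b]chromene]-5',7'-dicarbaldehyde | CC(C)C[C@@H]1c2c(O)c(C=O)c(O)c(C=O)c2O[C@H]2[C@]1(C)CC[C@@]21C=C(C(C)C)CC[C@H]1C | target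

Total step count: 13. Longest linear sequence: 11 steps (steps 1–4 and 7–13; steps 5 and 6 make the aryl enone 8).

Steps most likely to fail

Step 9 (key step). The hindered aldol equilibrium may lie on the open side long enough for enolate and aldehyde to be consumed by intermolecular aldol or hydride-transfer reactions, or the pyranone may close on the wrong face of the spiro carbon (poor diastereofacial selectivity relative to C1). The fallback sets out from enone aldehyde 9, so that step 8 is skipped. A cobalt-hydride aldol cycloreduction (Co(dpm)2 (cat.), dpm = dipivaloylmethanato, PhSiH3, 1,2-dichloroethane, rt) generates the enolate by hydrometalation under neutral conditions and closes the cyclopentane through a chelated, kinetically controlled transition state. It should give the neutral syn-aldol (2-fluoro-4,6-dimethoxyphenyl)[(1R,2S,5R,10R)-1-hydroxy-2,10-dimethyl-7-(propan-2-yl)spiro[4.5]dec-6-en-2-yl]methanone F1, from which unwanted diastereomers are removed. The pyranone is then closed in a separate SNAr step (NaH, DMF, 0 °C → rt), which comes back to the route at chromanone 13.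

Step 11. Hydride transfer to the planar C9' cation may show poor facial selectivity; delivery from the concave face would give the C9' epimer. The fallback sets out from chromanone 13 and replaces steps 10 and 11 by inverting the order in which hydrogen and the four-carbon unit reach C9', so that the face preferred by the nucleophile receives carbon instead of hydrogen. LiAlH4 reduction gives (1R,3a'R,6R,9a'R)-6',8'-dimethoxy-6,9a'-dimethyl-3-(propan-2-yl)-1',2',9',9a'-tetrahydro-3a'H-spiro[cyclohex-2-ene-1,3'-cyclopenta[b]chromen]-9'-ol F2. Ionisation with BF3·OEt2 in the presence of trimethyl(2-methylprop-2-en-1-yl)silane (Hosomi–Sakurai reaction of the benzylic cation) gives (1R,3a'S,6R,9'S,9a'R)-6',8'-dimethoxy-6,9a'-dimethyl-9'-(2-methylprop-2-en-1-yl)-3-(propan-2-yl)-1',2',9',9a'-tetrahydro-3a'H-spiro[cyclohex-2-ene-1,3'-cyclopenta[b]chromene] F3. Hydrogenation of its 1,1-disubstituted alkene with RhCl(PPh3)3 and H2, to which the trisubstituted ring alkene should be inert, comes back to the route at chroman 15.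

Step 12. The trisubstituted ring alkene may undergo hydrochlorination or cationic rearrangement under TiCl4 and HCl, or the reaction may stop after the first formylation because the ring is then deactivated. The fallback sets out from chroman 15. Electrophilic dibromination (NBS, MeCN, −20 °C; the trialkoxyarene should react far faster than the hindered alkene) gives (1R,3a'S,6R,9'S,9a'R)-5',7'-dibromo-6',8'-dimethoxy-6,9a'-dimethyl-9'-(2-methylpropyl)-3-(propan-2-yl)-1',2',9',9a'-tetrahydro-3a'H-spiro[cyclohex-2-ene-1,3'-cyclopenta[b]chromene] F4. Double bromine–lithium exchange (t-BuLi, THF, −78 °C) and quench with DMF come back to the route at dialdehyde 16 without any acid.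

Further compounds
F1 | step 9 | (2-fluoro-4,6-dimethoxyphenyl)[(1R,2S,5R,10R)-1-hydroxy-2,10-dimethyl-7-(propan-2-yl)spiro[4.5]dec-6-en-2-yl]methanone | O[C@H]1[C@@](C)(C(=O)c2c(F)cc(OC)cc2OC)CC[C@@]13C=C(C(C)C)CC[C@H]3C
F2 | step 11 | (1R,3a'R,6R,9a'R)-6',8'-dimethoxy-6,9a'-dimethyl-3-(propan-2-yl)-1',2',9',9a'-tetrahydro-3a'H-spiro[cyclohex-2-ene-1,3'-cyclopenta[b]chromen]-9'-ol (C9' epimers) | OC1c2c(OC)cc(OC)cc2O[C@H]2[C@]1(C)CC[C@@]21C=C(C(C)C)CC[C@H]1C
F3 | step 11 | (1R,3a'S,6R,9'S,9a'R)-6',8'-dimethoxy-6,9a'-dimethyl-9'-(2-methylprop-2-en-1-yl)-3-(propan-2-yl)-1',2',9',9a'-tetrahydro-3a'H-spiro[cyclohex-2-ene-1,3'-cyclopenta[b]chromene] | C=C(C)C[C@@H]1c2c(OC)cc(OC)cc2O[C@H]2[C@]1(C)CC[C@@]21C=C(C(C)C)CC[C@H]1C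
F4 | step 12 | (1R,3a'S,6R,9'S,9a'R)-5',7'-dibromo-6',8'-dimethoxy-6,9a'-dimethyl-9'-(2-methylpropyl)-3-(propan-2-yl)-1',2',9',9a'-tetrahydro-3a'H-spiro[cyclohex-2-ene-1,3'-cyclopenta[b]chromene] | CC(C)C[C@@H]1c2c(OC)c(Br)c(OC)c(Br)c2O[C@H]2[C@]1(C)CC[C@@]21C=C(C(C)C)CC[C@H]1C
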